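**Plan** (carotenoid numbering: ring C1–C6, chain C7–C15 and C15′–C8′; the furan is O–C8–C7=C6–C5)

- Retrosynthesis: cut C11=C12 (Wittig: C15 hydroxy-enal + C15 phosphonium ester), then the furan O–C5 bond, which leads back to a trans-7,8-oxirane next to the C5=C6 ring alkene. Further cuts: C9=C10 (HWE), the oxirane (Sharpless), C6–C7 (Heck) and, in the chain, C11′=C12′ (HWE on the C10 dialdehyde).
- Enabling feature: the 2,5-dihydrofuran O–C8–C7=C6–C5, fused to the cyclohexane at C5–C6, is the 1,3-oxygen-shift isomer of a 7,8-epoxide that carries the tetrasubstituted C5=C6 alkene; the tertiary allylic terminus C5 accepts the oxygen.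
- Forward order: cyclohexene from the chiral pool → oxirane → dihydrofuran by ring expansion → C15 enal; the polyene ylide is made separately; the two halves are joined last and the ester end is adjusted to the aldehyde.
- Stereochemistry: C3 comes from (4R,6R)-actinol with Mitsunobu inversion. C7 and C8 come from CBS reduction and matched Sharpless epoxidation. C5 is relayed from C7 in the ring expansion.
- The all-E chain comes from E-selective olefinations and the E,E,E-dialdehyde.

Key step: step 8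

Assumption: compounds 1, 13 and 15 are taken as catalogue compounds.

**Step 1**
Reactants: 1 (4R,6R)-4-hydroxy-2,2,6-trimethylcyclohexan-1-one
Product: 2 (1S,5R)-3,3,5-trimethyl-4-oxocyclohexyl benzoate
Conditions: PhCO2H, PPh3, DIAD, THF, 0 °C → rt
Reagents that add atoms: benzoic acid, O=C(O)c1ccccc1
Why: Mitsunobu esterification: benzoate displaces the oxyphosphonium by SN2, so the carbinol carbon is inverted (4R → 4S, the configuration needed at C3) while C6 is untouched; the C–O bond of 1 can sit axial, which leaves the equatorial backside open.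

**Step 2**
Reactants: 2 (1S,5R)-3,3,5-trimethyl-4-oxocyclohexyl benzoate
Product: 3 (1S)-3,5,5-trimethyl-4-[(trifluoromethanesulfonyl)oxy]cyclohex-3-en-1-yl benzoate
Conditions: KHMDS, THF, −78 °C; then PhNTf2, −78 → 0 °C
Reagents that add atoms: N-phenylbis(trifluoromethanesulfonimide), O=S(=O)(N(c1ccccc1)S(=O)(=O)C(F)(F)F)C(F)(F)F
Why: Enol triflate formation: only one α-carbon bears a hydrogen, so a single enolate forms and is O-triflated; the methyl-bearing stereocentre is erased as planned and the non-nucleophilic base should leave the benzoate alone.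

**Step 3**
Reactants: 3 (1S)-3,5,5-trimethyl-4-[(trifluoromethanesulfonyl)oxy]cyclohex-3-en-1-yl benzoate, 4 but-3-en-2-one
Product: 5 (1S)-3,5,5-trimethyl-4-[(1E)-3-oxobut-1-en-1-yl]cyclohex-3-en-1-yl benzoate
Conditions: Pd(OAc)2 (cat.), PPh3, Et3N, DMF, 70 °C
Reagents that add atoms: none
Why: Heck vinylation of the enol triflate: oxidative addition, syn-insertion of the enone and syn-β-hydride elimination should give the E-dienone and form C6–C7.

**Step 4**
Reactants: 5 (1S)-3,5,5-trimethyl-4-[(1E)-3-oxobut-1-en-1-yl]cyclohex-3-en-1-yl benzoate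
Product: 6 (1S)-4-[(1E,3S)-3-hydroxybut-1-en-1-yl]-3,5,5-trimethylcyclohex-3-en-1-yl benzoate
Conditions: (R)-2-methyl-CBS-oxazaborolidine (cat.), BH3·SMe2, THF/PhMe, −30 °C
Reagents that add atoms: none
Why: Corey–Bakshi–Shibata reduction: the (R)-catalyst directs hydride to one face of the alkenyl methyl ketone (alkenyl as the large group) and should give the S-carbinol; the reduction is 1,2-selective and spares the benzoate.

**Step 5**
Reactants: 6 (1S)-4-[(1E,3S)-3-hydroxybut-1-en-1-yl]-3,5,5-trimethylcyclohex-3-en-1-yl benzoate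
Product: 7 (1S)-4-{(2S,3S)-3-[(1S)-1-hydroxyethyl]oxiran-2-yl}-3,5,5-trimethylcyclohex-3-en-1-yl benzoate
Conditions: Ti(OiPr)4, L-(+)-DIPT, t-BuOOH, 4 Å MS, CH2Cl2, −20 °C
Reagents that add atoms: tert-butyl hydroperoxide, CC(C)(C)OO
Why: Katsuki–Sharpless asymmetric epoxidation in the matched pairing (S-carbinol with L-(+)-tartrate): titanium-bound peroxide is delivered to one face of C7=C8 and should set 7S,8S (erythro), while the non-allylic tetrasubstituted ring alkene is not touched.

**Step 6**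
Reactants: 7 (1S)-4-{(2S,3S)-3-[(1S)-1-hydroxyethyl]oxiran-2-yl}-3,5,5-trimethylcyclohex-3-en-1-yl benzoate
Product: 8 (1S)-4-[(2S,3R)-3-acetyloxiran-2-yl]-3,5,5-trimethylcyclohex-3-en-1-yl benzoate
Conditions: Dess–Martin periodinane, NaHCO3, CH2Cl2, 0 °C → rt
Reagents that add atoms: none
Why: Dess–Martin oxidation under buffered conditions should give the methyl ketone without opening the allylic oxirane; the auxiliary carbinol centre is removed (the descriptor at the neighbouring oxirane carbon changes only through CIP ranks).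

**Step 7**
Reactants: 8 (1S)-4-[(2S,3R)-3-acetyloxiran-2-yl]-3,5,5-trimethylcyclohex-3-en-1-yl benzoate
Product: 9 ethyl (2E)-3-{(2S,3S)-3-[(4S)-4-(benzoyloxy)-2,6,6-trimethylcyclohex-1-en-1-yl]oxiran-2-yl}but-2-enoate
Conditions: (EtO)2P(O)CH2CO2Et, NaH, THF, 0 °C → rt
Reagents that add atoms: triethyl phosphonoacetate, CCOC(=O)CP(=O)(OCC)OCC
Why: Horner–Wadsworth–Emmons olefination of the methyl ketone: the E-isomer (ester trans to the oxiranyl group) should dominate and a minor 2Z isomer is separable; the conjugated ester also makes the C8–O bond of the oxirane non-ionisable for step 8.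

**Step 8**
Reactants: 9 ethyl (2E)-3-{(2S,3S)-3-[(4S)-4-(benzoyloxy)-2,6,6-trimethylcyclohex-1-en-1-yl]oxiran-2-yl}but-2-enoate
Product: 10 ethyl (2E)-3-[(2R,6R,7aR)-6-(benzoyloxy)-4,4,7a-trimethyl-2,4,5,6,7,7a-hexahydro-1-benzofuran-2-yl]but-2-enoate
Conditions: Cu(hfacac)2 (5 mol %), PhMe, 90–110 °C
Reagents that add atoms: none
Why: Copper-catalysed ring expansion of a vinyl oxirane to a 2,5-dihydrofuran (the closest known type is the Cu(hfacac)2 rearrangement of 2-alkenyloxiranes): copper binds the oxirane oxygen and the allylic C7–O bond heterolyses with help of the C5=C6 π bond to a contact pair of a copper alkoxide on C8 and an allyl cation C7–C6–C5 that is tertiary at C5. The alkoxide then bonds to C5, which closes the furan in a formal 5-endo mode (net 1,3-shift of oxygen from C7 to C5) and moves the double bond to C6=C7. C8 keeps its configuration because its C–O bond is never broken (2S in the oxirane becomes 2R in the product only through CIP ranks). C5 is set by chirality transfer from C7: closure needs the s-cis rotamer about C6–C7, in which the 7S centre holds the departing oxygen over one face of the cyclohexene, and collapse on that same face (suprafacial) should give 7aR, cis to the ring ester oxygen. The step needs cleavage of C7–O and not C8–O, which is secured by the electron-rich tetrasubstituted ring alkene on C7 against the ester-conjugated alkene on C8, which cannot carry positive charge. It also needs closure to outrun hydride shift or proton loss, which the bound alkoxide and the non-basic medium favour.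

**Step 9**
Reactants: 10 ethyl (2E)-3-[(2R,6R,7aR)-6-(benzoyloxy)-4,4,7a-trimethyl-2,4,5,6,7,7a-hexahydro-1-benzofuran-2-yl]but-2-enoate
Product: 11 (2R,6R,7aR)-2-[(2E)-4-hydroxybut-2-en-2-yl]-4,4,7a-trimethyl-2,4,5,6,7,7a-hexahydro-1-benzofuran-6-ol
Conditions: DIBAL-H (excess), CH2Cl2, −78 → 0 °C; Rochelle salt
Reagents that add atoms: none
Why: DIBAL-H reduces the conjugated ester 1,2 to the allylic alcohol and cleaves the benzoate in the same operation; the allylic ether and the stereocentres should not be affected at low temperature.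

**Step 10**
Reactants: 11 (2R,6R,7aR)-2-[(2E)-4-hydroxybut-2-en-2-yl]-4,4,7a-trimethyl-2,4,5,6,7,7a-hexahydro-1-benzofuran-6-ol
Product: 12 (2E)-3-[(2R,6R,7aR)-6-hydroxy-4,4,7a-trimethyl-2,4,5,6,7,7a-hexahydro-1-benzofuran-2-yl]but-2-enal
Conditions: activated MnO2, CH2Cl2, rt
Reagents that add atoms: none
Why: MnO2 oxidises only the primary allylic alcohol; the saturated secondary alcohol stays, and the neutral medium should keep the allylic ether centre C2 intact.

**Step 11**
Reactants: 13 ethyl (2E)-4-bromo-2-methylbut-2-enoate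
Product: 14 ethyl (2E)-4-(diethoxyphosphoryl)-2-methylbut-2-enoate
Conditions: P(OEt)3, neat, 130 °C
Reagents that add atoms: triethyl phosphite, CCOP(OCC)OCC
Why: Michaelis–Arbuzov reaction of the primary allylic bromide; SN2 at the CH2 group keeps the E-alkene.

**Step 12**
Reactants: 14 ethyl (2E)-4-(diethoxyphosphoryl)-2-methylbut-2-enoate, 15 (2E,4E,6E)-2,7-dimethylocta-2,4,6-trienedial
Product: 17 ethyl (2E,4E,6E,8E,10E)-2,6,11-trimethyl-12-oxododeca-2,4,6,8,10-pentaenoate, via sodium phosphonate carbanion 16 (not isolated)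
Conditions: NaH, THF, 0 °C; then added to 15 (3 equiv), −40 → 0 °C
Reagents that add atoms: none
Why: Vinylogous Horner–Wadsworth–Emmons olefination: the anion reacts through its α-carbon with one aldehyde of the symmetric dialdehyde, which is used in excess so that mono-olefination should prevail; the new disubstituted alkene forms E.

**Step 13**
Reactants: 17 ethyl (2E,4E,6E,8E,10E)-2,6,11-trimethyl-12-oxododeca-2,4,6,8,10-pentaenoate
Product: 18 ethyl (2E,4E,6E,8E,10E)-12-hydroxy-2,6,11-trimethyldodeca-2,4,6,8,10-pentaenoate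
Conditions: NaBH4, EtOH/THF, −10 °C
Reagents that add atoms: none
Why: Borohydride reduces the aldehyde 1,2 and leaves the conjugated ester.

**Step 14**
Reactants: 18 ethyl (2E,4E,6E,8E,10E)-12-hydroxy-2,6,11-trimethyldodeca-2,4,6,8,10-pentaenoate
Product: 19 [(2E,4E,6E,8E,10E)-12-ethoxy-2,7,11-trimethyl-12-oxododeca-2,4,6,8,10-pentaen-1-yl]triphenylphosphonium bromide
Conditions: PPh3·HBr, CH2Cl2, rt
Reagents that add atoms: triphenylphosphine hydrobromide, [Br-].[PH+](c1ccccc1)(c1ccccc1)c1ccccc1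
Why: Phosphonium salt formation from an allylic alcohol: protonation and loss of water, then attack of the phosphine at the terminal carbon, which keeps the pentaene ester in conjugation.

**Step 15**
Reactants: 12 (2E)-3-[(2R,6R,7aR)-6-hydroxy-4,4,7a-trimethyl-2,4,5,6,7,7a-hexahydro-1-benzofuran-2-yl]but-2-enal, 19 [(2E,4E,6E,8E,10E)-12-ethoxy-2,7,11-trimethyl-12-oxododeca-2,4,6,8,10-pentaen-1-yl]triphenylphosphonium bromide
Product: 21 ethyl (2E,4E,6E,8E,10E,12E,14E)-15-[(2R,6R,7aR)-6-hydroxy-4,4,7a-trimethyl-2,4,5,6,7,7a-hexahydro-1-benzofuran-2-yl]-2,6,11-trimethylhexadeca-2,4,6,8,10,12,14-heptaenoate, via phosphorus ylide 20 (not isolated)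
Conditions: 1,2-epoxybutane, EtOH, reflux
Reagents that add atoms: none
Why: Wittig olefination forming C11=C12: epoxybutane scavenges HBr so the ylide forms without strong base, which tolerates the free hydroxyl and the allylic ether centre; the polyenyl ylide should give mainly the E-alkene and any 11Z isomer should equilibrate to all-E on heating.

**Step 16**
Reactants: 21 ethyl (2E,4E,6E,8E,10E,12E,14E)-15-[(2R,6R,7aR)-6-hydroxy-4,4,7a-trimethyl-2,4,5,6,7,7a-hexahydro-1-benzofuran-2-yl]-2,6,11-trimethylhexadeca-2,4,6,8,10,12,14-heptaenoate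
Product: 22 (2R,6R,7aR)-2-[(2E,4E,6E,8E,10E,12E,14E)-16-hydroxy-6,11,15-trimethylhexadeca-2,4,6,8,10,12,14-heptaen-2-yl]-4,4,7a-trimethyl-2,4,5,6,7,7a-hexahydro-1-benzofuran-6-ol
Conditions: DIBAL-H, CH2Cl2, −78 °C; Rochelle salt
Reagents that add atoms: none
Why: DIBAL-H reduces the conjugated ester 1,2 to the allylic alcohol; the free hydroxyl only consumes one extra equivalent.

**Step 17**
Reactants: 22 (2R,6R,7aR)-2-[(2E,4E,6E,8E,10E,12E,14E)-16-hydroxy-6,11,15-trimethylhexadeca-2,4,6,8,10,12,14-heptaen-2-yl]-4,4,7a-trimethyl-2,4,5,6,7,7a-hexahydro-1-benzofuran-6-ol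
Product: 23 (2E,4E,6E,8E,10E,12E,14E)-15-[(2R,6R,7aR)-6-hydroxy-4,4,7a-trimethyl-2,4,5,6,7,7a-hexahydro-1-benzofuran-2-yl]-2,6,11-trimethylhexadeca-2,4,6,8,10,12,14-heptaenal
Conditions: activated MnO2, CH2Cl2, rt, dark
Reagents that add atoms: none
Why: MnO2 oxidises the allylic polyenyl alcohol to the aldehyde under neutral conditions; the secondary alcohol and the acid-sensitive dihydrofuran are left as they are.

**Compound list**

1 | (4R,6R)-4-hydroxy-2,2,6-trimethylcyclohexan-1-one | C[C@@H]1C[C@@H](O)CC(C)(C)C1=O | starting material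
2 | (1S,5R)-3,3,5-trimethyl-4-oxocyclohexyl benzoate | C[C@@H]1C[C@H](OC(=O)c2ccccc2)CC(C)(C)C1=O | intermediate
3 | (1S)-3,5,5-trimethyl-4-[(trifluoromethanesulfonyl)oxy]cyclohex-3-en-1-yl benzoate | CC1=C(OS(=O)(=O)C(F)(F)F)C(C)(C)C[C@@H](OC(=O)c2ccccc2)C1 | intermediate
4 | but-3-en-2-one | CC(=O)C=C | starting material
5 | (1S)-3,5,5-trimethyl-4-[(1E)-3-oxobut-1-en-1-yl]cyclohex-3-en-1-yl benzoate | CC(=O)/C=C/C1=C(C)C[C@H](OC(=O)c2ccccc2)CC1(C)C | intermediate
6 | (1S)-4-[(1E,3S)-3-hydroxybut-1-en-1-yl]-3,5,5-trimethylcyclohex-3-en-1-yl benzoate | C[C@H](O)/C=C/C1=C(C)C[C@H](OC(=O)c2ccccc2)CC1(C)C | intermediate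
7 | (1S)-4-{(2S,3S)-3-[(1S)-1-hydroxyethyl]oxiran-2-yl}-3,5,5-trimethylcyclohex-3-en-1-yl benzoate | C[C@H](O)[C@@H]1O[C@H]1C2=C(C)C[C@H](OC(=O)c3ccccc3)CC2(C)C | intermediate
8 | (1S)-4-[(2S,3R)-3-acetyloxiran-2-yl]-3,5,5-trimethylcyclohex-3-en-1-yl benzoate | CC(=O)[C@@H]1O[C@H]1C2=C(C)C[C@H](OC(=O)c3ccccc3)CC2(C)C | intermediate
9 | ethyl (2E)-3-{(2S,3S)-3-[(4S)-4-(benzoyloxy)-2,6,6-trimethylcyclohex-1-en-1-yl]oxiran-2-yl}but-2-enoate | CCOC(=O)/C=C(\C)[C@@H]1O[C@H]1C2=C(C)C[C@H](OC(=O)c3ccccc3)CC2(C)C | intermediate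
10 | ethyl (2E)-3-[(2R,6R,7aR)-6-(benzoyloxy)-4,4,7a-trimethyl-2,4,5,6,7,7a-hexahydro-1-benzofuran-2-yl]but-2-enoate | CCOC(=O)/C=C(\C)[C@H]1C=C2C(C)(C)C[C@@H](OC(=O)c3ccccc3)C[C@@]2(C)O1 | intermediate
11 | (2R,6R,7aR)-2-[(2E)-4-hydroxybut-2-en-2-yl]-4,4,7a-trimethyl-2,4,5,6,7,7a-hexahydro-1-benzofuran-6-ol | OC/C=C(\C)[C@H]1C=C2C(C)(C)C[C@@H](O)C[C@@]2(C)O1 | intermediate
12 | (2E)-3-[(2R,6R,7aR)-6-hydroxy-4,4,7a-trimethyl-2,4,5,6,7,7a-hexahydro-1-benzofuran-2-yl]but-2-enal | O=C/C=C(\C)[C@H]1C=C2C(C)(C)C[C@@H](O)C[C@@]2(C)O1 | intermediate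
13 | ethyl (2E)-4-bromo-2-methylbut-2-enoate | CCOC(=O)/C(C)=C/CBr | starting material
14 | ethyl (2E)-4-(diethoxyphosphoryl)-2-methylbut-2-enoate | CCOC(=O)/C(C)=C/CP(=O)(OCC)OCC | intermediate
15 | (2E,4E,6E)-2,7-dimethylocta-2,4,6-trienedial | O=C/C(C)=C/C=C/C=C(C)/C=O | starting material
16 | sodium salt of the C4 carbanion of 14 | CCOC(=O)/C(C)=C/[CH-]P(=O)(OCC)OCC.[Na+] | intermediate (not isolated)
17 | ethyl (2E,4E,6E,8E,10E)-2,6,11-trimethyl-12-oxododeca-2,4,6,8,10-pentaenoate | CCOC(=O)/C(C)=C/C=C/C(C)=C/C=C/C=C(C)/C=O | intermediate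
18 | ethyl (2E,4E,6E,8E,10E)-12-hydroxy-2,6,11-trimethyldodeca-2,4,6,8,10-pentaenoate | CCOC(=O)/C(C)=C/C=C/C(C)=C/C=C/C=C(C)/CO | intermediate
19 | [(2E,4E,6E,8E,10E)-12-ethoxy-2,7,11-trimethyl-12-oxododeca-2,4,6,8,10-pentaen-1-yl]triphenylphosphonium bromide | CCOC(=O)/C(C)=C/C=C/C(C)=C/C=C/C=C(C)/C[P+](c1ccccc1)(c1ccccc1)c1ccccc1.[Br-] | intermediate
20 | ylide of 19 (deprotonated at C1 of the chain) | CCOC(=O)/C(C)=C/C=C/C(C)=C/C=C/C=C(C)/[CH-][P+](c1ccccc1)(c1ccccc1)c1ccccc1 | intermediate (not isolated)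
21 | ethyl (2E,4E,6E,8E,10E,12E,14E)-15-[(2R,6R,7aR)-6-hydroxy-4,4,7a-trimethyl-2,4,5,6,7,7a-hexahydro-1-benzofuran-2-yl]-2,6,11-trimethylhexadeca-2,4,6,8,10,12,14-heptaenoate | CCOC(=O)/C(C)=C/C=C/C(C)=C/C=C/C=C(C)/C=C/C=C(\C)[C@H]1C=C2C(C)(C)C[C@@H](O)C[C@@]2(C)O1 | intermediate
22 | (2R,6R,7aR)-2-[(2E,4E,6E,8E,10E,12E,14E)-16-hydroxy-6,11,15-trimethylhexadeca-2,4,6,8,10,12,14-heptaen-2-yl]-4,4,7a-trimethyl-2,4,5,6,7,7a-hexahydro-1-benzofuran-6-ol | OC/C(C)=C/C=C/C(C)=C/C=C/C=C(C)/C=C/C=C(\C)[C@H]1C=C2C(C)(C)C[C@@H](O)C[C@@]2(C)O1 | intermediate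
23 | (2E,4E,6E,8E,10E,12E,14E)-15-[(2R,6R,7aR)-6-hydroxy-4,4,7a-trimethyl-2,4,5,6,7,7a-hexahydro-1-benzofuran-2-yl]-2,6,11-trimethylhexadeca-2,4,6,8,10,12,14-heptaenal | C\C(C=O)=C/C=C/C(C)=C/C=C/C=C(C)/C=C/C=C(\C)[C@H]1C=C2C(C)(C)C[C@@H](O)C[C@@]2(C)O1 | target

**Count and risks**

Total step count: 17. Longest linear sequence: 13 steps (steps 1–10 and 15–17).

Step 8 may fail through loss of regiocontrol in the C–O heterolysis (opening on the ester side), through 1,2-hydride shift or proton loss from the allyl cation, or through leakage of the ion pair to the other face of C5. The fallback sets out from 5 and returns at 11, and forms the furan the other way round, from an oxygen already on C5. Olefination of 5 with triethyl phosphonoacetate and NaH should give ethyl (2E,4E)-5-[(4S)-4-(benzoyloxy)-2,6,6-trimethylcyclohex-1-en-1-yl]-3-methylpenta-2,4-dienoate F1. Ethanolysis of the benzoate (K2CO3, EtOH) should give ethyl (2E,4E)-5-[(4S)-4-hydroxy-2,6,6-trimethylcyclohex-1-en-1-yl]-3-methylpenta-2,4-dienoate F2. Hydroxyl-directed epoxidation (VO(acac)2, t-BuOOH, PhMe) should place the oxygen on the ring alkene cis to the hydroxyl and give ethyl (2E,4E)-5-[(1S,4R,6R)-4-hydroxy-2,2,6-trimethyl-7-oxabicyclo[4.1.0]heptan-1-yl]-3-methylpenta-2,4-dienoate F3. Mild acid (PPTS or a trace of HCl in CHCl3, 0 °C) should rearrange the epoxide to the furanoid oxide as a pair of C8 epimers, from which ethyl (2E)-3-[(2R,6R,7aR)-6-hydroxy-4,4,7a-trimethyl-2,4,5,6,7,7a-hexahydro-1-benzofuran-2-yl]but-2-enoate F4 is separated by chromatography. Reduction with DIBAL-H then gives 11.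

Step 3 may fail through slow oxidative addition and insertion at the tetrasubstituted, doubly flanked enol triflate, with reduction of the triflate or polymerisation of the enone taking over. The fallback sets out from 3 and returns at 6, which also bypasses step 4. Palladium-catalysed hydrostannation of commercial (S)-but-3-yn-2-ol with Bu3SnH should give (3E,2S)-4-(tributylstannyl)but-3-en-2-ol F5, with the carbinol centre taken from the chiral pool. Stille coupling of F5 with 3 (Pd2(dba)3, AsPh3, NMP, 60 °C) should give 6 directly.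

Step 5 may fail through Lewis-acid opening of the newly formed tertiary-allylic oxirane by the neighbouring hydroxyl or by isopropoxide during the epoxidation or its work-up. The fallback sets out from 5 and returns at 8, which bypasses steps 4–6 and never forms a hydroxy epoxide. It is a direct catalytic asymmetric nucleophilic epoxidation of the enone (La(OiPr)3, (S)-BINOL, Ph3As=O, t-BuOOH, 4 Å MS, THF, rt), in which hydroperoxide adds to C7 and the enolate closes onto oxygen to give the trans-epoxy ketone. The BINOL antipode is chosen to deliver the (2S,3R)-oxirane. No new compound is made (F0).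

**Further compounds**

F1 | step 8 | ethyl (2E,4E)-5-[(4S)-4-(benzoyloxy)-2,6,6-trimethylcyclohex-1-en-1-yl]-3-methylpenta-2,4-dienoate | CCOC(=O)/C=C(C)/C=C/C1=C(C)C[C@H](OC(=O)c2ccccc2)CC1(C)C
F2 | step 8 | ethyl (2E,4E)-5-[(4S)-4-hydroxy-2,6,6-trimethylcyclohex-1-en-1-yl]-3-methylpenta-2,4-dienoate | CCOC(=O)/C=C(C)/C=C/C1=C(C)C[C@H](O)CC1(C)C
F3 | step 8 | ethyl (2E,4E)-5-[(1S,4R,6R)-4-hydroxy-2,2,6-trimethyl-7-oxabicyclo[4.1.0]heptan-1-yl]-3-methylpenta-2,4-dienoate | C[C@@]12C[C@H](O)CC(C)(C)[C@@]1(O2)/C=C/C(C)=C/C(=O)OCC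
F4 | step 8 | ethyl (2E)-3-[(2R,6R,7aR)-6-hydroxy-4,4,7a-trimethyl-2,4,5,6,7,7a-hexahydro-1-benzofuran-2-yl]but-2-enoate | CCOC(=O)/C=C(\C)[C@H]1C=C2C(C)(C)C[C@@H](O)C[C@@]2(C)O1
F5 | step 3 | (3E,2S)-4-(tributylstannyl)but-3-en-2-ol | C[C@H](O)/C=C/[Sn](CCCC)(CCCC)CCCC
F0 | step 5 | none | none
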